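Ring A is the pyranone. Ring B is the benzene ring, numbered C1' (bears the bridging CH2), C2' (OMe), C3' (H), C4' (OH), C5' (acyl), C6' (OH).
Retrosynthesis: the C5'–acyl bond is cut first (back to an ester on O6'). Ring B is then opened at C6'–C1', C2'–C3' and C5'–C6' into a 3-alkoxycyclobutenone and a methyl ynol ether. The CH2–C(sp) bond beside ring A is cut next, and ring A last (ketone plus malonyl unit).
Enabling feature: ring B carries oxygen on C2', C4' and C6', alternating with C1', C3' and C5'. C1'–C2'(OMe) is therefore the imprint of a methoxyalkyne, and C3'–C4'(O)–C5'–C6'(O) that of the four ring carbons of a 3-oxycyclobutenone.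
Forward: ring A is made in step 1, benzylated, given a C3 bromomethyl arm and joined to methoxyacetylene. Ring B is grown onto the alkyne in step 9. The acyl chain enters through O6' and is moved to C5' last.
Stereochemistry: the single stereocentre, (R) at C2 of the acyl chain, is bought as (2R)-2-methylbutanoic acid; no step creates a stereocentre.

Key step: step 9

Assumption: methoxyacetylene is made and used as a cold THF solution, and (2R)-2-methylbutanoic acid and cyclobutane-1,3-dione are bought, the acid in high enantiomeric purity.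

Step 1
Reactants: 1 pentan-3-one; 2 malonyl dichloride
Product: 3 6-ethyl-4-hydroxy-5-methylpyran-2-one
Conditions: Et2O, 0 °C to reflux, HCl swept out with N2
Reagents that add atoms: none
Why: Ketone–malonyl dichloride pyrone annulation (C-acylation of the enol, then O-acylation/lactonisation with loss of two HCl); the symmetry of the ketone allows only one regiochemical outcome.

Step 2
Reactants: 3 6-ethyl-4-hydroxy-5-methylpyran-2-one
Product: 4 4-(benzyloxy)-6-ethyl-5-methylpyran-2-one
Conditions: BnBr, K2CO3, DMF, 50 °C
Reagents that add atoms: benzyl bromide, BrCc1ccccc1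
Why: Williamson O-alkylation of the vinylogous acid as its potassium salt in a dipolar aprotic solvent, which should favour O4 over C3.

Step 3
Reactants: 4 4-(benzyloxy)-6-ethyl-5-methylpyran-2-one
Product: 5 4-(benzyloxy)-3-bromo-6-ethyl-5-methylpyran-2-one
Conditions: NBS, MeCN, 0 to 25 °C, dark
Reagents that add atoms: N-bromosuccinimide, O=C1CCC(=O)N1Br
Why: Electrophilic bromination of the push-pull enol ether at C3, the only unsubstituted ring carbon, under ionic conditions that leave the benzylic and allylic C–H bonds alone.

Step 4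
Reactants: 5 4-(benzyloxy)-3-bromo-6-ethyl-5-methylpyran-2-one; 6 (tributylstannyl)methanol
Product: 7 4-(benzyloxy)-6-ethyl-3-(hydroxymethyl)-5-methylpyran-2-one
Conditions: Pd(PPh3)4 (5 mol %), 1,4-dioxane, 95 °C
Reagents that add atoms: none
Why: Stille hydroxymethylation, in which zerovalent palladium inserts into the activated C3–Br bond and the CH2OH group is transferred from tin under neutral conditions that spare the lactone and the benzyl enol ether.

Step 5
Reactants: 7 4-(benzyloxy)-6-ethyl-3-(hydroxymethyl)-5-methylpyran-2-one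
Product: 8 4-(benzyloxy)-3-(bromomethyl)-6-ethyl-5-methylpyran-2-one
Conditions: CBr4, PPh3, CH2Cl2, 0 °C; used at once
Reagents that add atoms: tetrabromomethane, BrC(Br)(Br)Br
Why: Appel reaction, which converts the primary allylic-type alcohol into the bromide without free HBr that would cleave the benzyl enol ether.

Step 6
Reactants: 9 2-chloro-1,1-dimethoxyethane
Product: 11 methoxyethyne, via sodium methoxyacetylide 10 (not isolated)
Conditions: NaNH2 (3 equiv), NH3 (l), −33 °C; then cold aq. NaCl, distilled into THF at −78 °C
Reagents that add atoms: none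
Why: Twofold base-induced elimination (HCl, then MeOH) followed by deprotonation, the standard preparation of alkoxyacetylenes; isolating the alkyne keeps secondary amines away from bromide 8 in the next step.

Step 7
Reactants: 11 methoxyethyne; 8 4-(benzyloxy)-3-(bromomethyl)-6-ethyl-5-methylpyran-2-one
Product: 13 4-(benzyloxy)-6-ethyl-3-(3-methoxyprop-2-yn-1-yl)-5-methylpyran-2-one, via lithium methoxyacetylide 12 (not isolated)
Conditions: n-BuLi, THF, −78 °C; then 8, DMPU, −78 to −20 °C; NaHCO3 work-up, Et3N-deactivated silica
Reagents that add atoms: none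
Why: SN2 alkylation of a lithium alkoxyacetylide by an activated primary bromide in THF/DMPU at low temperature, where substitution should outrun attack on the vinylogous carbonate or deprotonation of the 6-ethyl group.

Step 8
Reactants: 14 cyclobutane-1,3-dione
Product: 15 3-(benzyloxy)cyclobut-2-en-1-one
Conditions: BnOH, PPh3, DIAD, THF, 0 to 25 °C
Reagents that add atoms: benzyl alcohol, OCc1ccccc1
Why: Mitsunobu O-alkylation of the strongly acidic enol form under neutral conditions, which avoids acid- or base-induced opening of the strained dione.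

Step 9
Reactants: 13 4-(benzyloxy)-6-ethyl-3-(3-methoxyprop-2-yn-1-yl)-5-methylpyran-2-one; 15 3-(benzyloxy)cyclobut-2-en-1-one
Product: 20 4-(benzyloxy)-3-{[4-(benzyloxy)-2-hydroxy-6-methoxyphenyl]methyl}-6-ethyl-5-methylpyran-2-one, via vinylketene 16 (not isolated), via vinylcyclobutenone 17 (not isolated), via dienylketene 18 (not isolated), via cyclohexadienone 19 (not isolated)
Conditions: 15 (1.5 equiv, added in portions), toluene, 80 to 110 °C, sealed tube under argon
Reagents that add atoms: none
Why: Danheiser benzannulation: thermal conrotatory four-electron opening of 15 gives alkoxyvinylketene 16, which adds [2+2] to ynol ether 13 so that the alkyne carbon β to OMe bonds to the ketene carbonyl carbon (C6'–C1') and the OMe-bearing carbon to the ketene α-carbon (C2'–C3'), giving 17. Four-electron opening of 17 gives dienylketene 18, ring B closes by thermal disrotatory six-electron electrocyclisation (C5'–C6'), and tautomerisation of 19 gives the phenol with O6' free. The closest known reactions are thermal benzannulations of cyclobutenones, including 3-oxygenated ones, with alkoxy- and silyloxyalkynes to give resorcinol derivatives. No stereocentre is formed. The step needs one regiochemistry in the ketene–alkyne addition, which the polarisation of the ynol ether secures, and preference for the alkyne over the pyrone, which the far higher ketenophilicity of the ynol ether and the neutral medium should provide. A methyl ynol ether is used because it cannot lose an alkene by retro-ene fragmentation at this temperature.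

Step 10
Reactants: 20 4-(benzyloxy)-3-{[4-(benzyloxy)-2-hydroxy-6-methoxyphenyl]methyl}-6-ethyl-5-methylpyran-2-one; 21 (2R)-2-methylbutanoic acid
Product: 22 5-(benzyloxy)-2-{[4-(benzyloxy)-6-ethyl-5-methyl-2-oxopyran-3-yl]methyl}-3-methoxyphenyl (2R)-2-methylbutanoate
Conditions: DCC, DMAP (10 mol %), CH2Cl2, 0 to 25 °C
Reagents that add atoms: none
Why: Steglich esterification of the only free hydroxyl; catalytic DMAP at low temperature should leave the α-stereocentre of the acid intact.

Step 11
Reactants: 22 5-(benzyloxy)-2-{[4-(benzyloxy)-6-ethyl-5-methyl-2-oxopyran-3-yl]methyl}-3-methoxyphenyl (2R)-2-methylbutanoate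
Product: 23 2-[(6-ethyl-4-hydroxy-5-methyl-2-oxopyran-3-yl)methyl]-5-hydroxy-3-methoxyphenyl (2R)-2-methylbutanoate
Conditions: H2 (1 atm), 10% Pd/C, EtOAc, 25 °C
Reagents that add atoms: none
Why: Hydrogenolysis of both benzyl ethers at atmospheric pressure should spare the aryl ester, the pyranone and the stereocentre, and removes the Lewis-acid-labile groups before the rearrangement.

Step 12
Reactants: 23 2-[(6-ethyl-4-hydroxy-5-methyl-2-oxopyran-3-yl)methyl]-5-hydroxy-3-methoxyphenyl (2R)-2-methylbutanoate
Product: 24 3-({2,4-dihydroxy-6-methoxy-3-[(2R)-2-methylbutanoyl]phenyl}methyl)-6-ethyl-4-hydroxy-5-methylpyran-2-one (target)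
Conditions: TiCl4 (4 equiv), CH2Cl2/MeNO2, 0 to 25 °C; aq. HCl work-up
Reagents that add atoms: none
Why: Fries rearrangement, in which TiCl4 activates the ester and delivers the acyl group to C5', the only free carbon ortho to O6', giving the doubly chelated 2,6-dihydroxyaryl ketone as the favoured isomer with the stereocentre carried over from 21.

Compound list
1 | pentan-3-one | CCC(=O)CC | starting material
2 | malonyl dichloride | O=C(Cl)CC(=O)Cl | starting material
3 | 6-ethyl-4-hydroxy-5-methylpyran-2-one | CCc1oc(=O)cc(O)c1C | intermediate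
4 | 4-(benzyloxy)-6-ethyl-5-methylpyran-2-one | CCc1oc(=O)cc(OCc2ccccc2)c1C | intermediate
5 | 4-(benzyloxy)-3-bromo-6-ethyl-5-methylpyran-2-one | CCc1oc(=O)c(Br)c(OCc2ccccc2)c1C | intermediate
6 | (tributylstannyl)methanol | CCCC[Sn](CCCC)(CCCC)CO | starting material
7 | 4-(benzyloxy)-6-ethyl-3-(hydroxymethyl)-5-methylpyran-2-one | CCc1oc(=O)c(CO)c(OCc2ccccc2)c1C | intermediate
8 | 4-(benzyloxy)-3-(bromomethyl)-6-ethyl-5-methylpyran-2-one | CCc1oc(=O)c(CBr)c(OCc2ccccc2)c1C | intermediate
9 | 2-chloro-1,1-dimethoxyethane (chloroacetaldehyde dimethyl acetal) | COC(CCl)OC | starting material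
10 | sodium methoxyacetylide | [Na+].[C-]#COC | intermediate
11 | methoxyethyne (methoxyacetylene) | COC#C | intermediate
12 | lithium methoxyacetylide | [Li+].[C-]#COC | intermediate
13 | 4-(benzyloxy)-6-ethyl-3-(3-methoxyprop-2-yn-1-yl)-5-methylpyran-2-one | CCc1oc(=O)c(CC#COC)c(OCc2ccccc2)c1C | intermediate
14 | cyclobutane-1,3-dione | O=C1CC(=O)C1 | starting material
15 | 3-(benzyloxy)cyclobut-2-en-1-one | O=C1C=C(OCc2ccccc2)C1 | intermediate
16 | 3-(benzyloxy)buta-1,3-dien-1-one (vinylketene) | O=C=CC(=C)OCc1ccccc1 | intermediate
17 | 4-(benzyloxy)-3-({3-[1-(benzyloxy)ethenyl]-2-methoxy-4-oxocyclobut-1-en-1-yl}methyl)-6-ethyl-5-methylpyran-2-one (vinylcyclobutenone, racemic) | CCc1oc(=O)c(CC2=C(OC)C(C(=C)OCc3ccccc3)C2=O)c(OCc2ccccc2)c1C | intermediate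
18 | 5-(benzyloxy)-2-{[4-(benzyloxy)-6-ethyl-5-methyl-2-oxopyran-3-yl]methyl}-3-methoxyhexa-1,3,5-trien-1-one (dienylketene) | CCc1oc(=O)c(CC(=C=O)C(OC)=CC(=C)OCc2ccccc2)c(OCc2ccccc2)c1C | intermediate
19 | 4-(benzyloxy)-3-{[4-(benzyloxy)-2-methoxy-6-oxocyclohexa-1,3-dien-1-yl]methyl}-6-ethyl-5-methylpyran-2-one (cyclohexadienone) | CCc1oc(=O)c(CC2=C(OC)C=C(OCc3ccccc3)CC2=O)c(OCc2ccccc2)c1C | intermediate
20 | 4-(benzyloxy)-3-{[4-(benzyloxy)-2-hydroxy-6-methoxyphenyl]methyl}-6-ethyl-5-methylpyran-2-one | CCc1oc(=O)c(Cc2c(OC)cc(OCc3ccccc3)cc2O)c(OCc2ccccc2)c1C | intermediate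
21 | (2R)-2-methylbutanoic acid | OC(=O)[C@H](C)CC | starting material
22 | 5-(benzyloxy)-2-{[4-(benzyloxy)-6-ethyl-5-methyl-2-oxopyran-3-yl]methyl}-3-methoxyphenyl (2R)-2-methylbutanoate | CCc1oc(=O)c(Cc2c(OC)cc(OCc3ccccc3)cc2OC(=O)[C@H](C)CC)c(OCc2ccccc2)c1C | intermediate
23 | 2-[(6-ethyl-4-hydroxy-5-methyl-2-oxopyran-3-yl)methyl]-5-hydroxy-3-methoxyphenyl (2R)-2-methylbutanoate | CCc1oc(=O)c(Cc2c(OC)cc(O)cc2OC(=O)[C@H](C)CC)c(O)c1C | intermediate
24 | 3-({2,4-dihydroxy-6-methoxy-3-[(2R)-2-methylbutanoyl]phenyl}methyl)-6-ethyl-4-hydroxy-5-methylpyran-2-one | CCc1oc(=O)c(Cc2c(OC)cc(O)c(C(=O)[C@H](C)CC)c2O)c(O)c1C | target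

Total step count: 12. Longest linear sequence: 10 steps (steps 1–5, 7, 9–12, from pentan-3-one).

Steps most likely to fail

Step 9. The enol-ether oxygen stabilises the four-membered enone, so ring opening may be slow. At the temperature then needed, the vinylketene may dimerise or acylate the product phenol, and the ynol ether may decay before it is consumed. The fallback sets out from 3 and 21 and rejoins the route at 24. It gives up the cycloaddition for methylene bridging of a finished acylphloroglucinol. Acid 21 with oxalyl chloride (cat. DMF, CH2Cl2) should give (2R)-2-methylbutanoyl chloride F1. Friedel–Crafts acylation of phloroglucinol with F1 (AlCl3, CH2Cl2/PhNO2, 0 °C) should give (2R)-2-methyl-1-(2,4,6-trihydroxyphenyl)butan-1-one F2. Methylation of the one hydroxyl not hydrogen-bonded to the ketone (Me2SO4, 1 equiv, K2CO3, acetone) should give (2R)-1-(2,6-dihydroxy-4-methoxyphenyl)-2-methylbutan-1-one F3. Mannich aminomethylation with dimethylmethylideneammonium iodide should give (2R)-1-{3-[(dimethylamino)methyl]-2,6-dihydroxy-4-methoxyphenyl}-2-methylbutan-1-one F4. Heating F4 with pyrone 3 (MeCN, 80 °C) should expel dimethylamine to an ortho-quinone methide that C3 of 3 traps, giving 24. The two free ring positions of F3 are equivalent, so no regiochemical question arises.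

Step 7. The acetylide is also a base and a hard nucleophile. Addition to the lactone carbonyl, deprotonation at the 6-ethyl group, SN2' attack at C4 and base-induced propargyl-to-allenyl isomerisation all compete with substitution. The fallback sets out from 11 and 8 and returns at 13. Alkyne 11 is lithiated (n-BuLi, THF, −78 °C) and quenched with Bu3SnCl to give tributyl(methoxyethynyl)stannane F5. F5 is joined to 8 by Stille coupling (Pd(PPh3)4, THF, 50 °C), a neutral cross-coupling in which no free acetylide meets the pyranone.

Step 12. Acyl transfer between oxygens or between molecules before C–C bond formation would open the way to acylation at C3'. The Lewis acid may also enolise the activated acyl group and erode the stereocentre, or split the acid-sensitive methylene bridge. The fallback sets out from 20 and returns at 24, with the benzyl ethers kept on during C-acylation. Phenol 20 is converted with EtMgBr (1 equiv, toluene, 0 °C) into its bromomagnesium phenoxide. This should take up (2R)-2-methylbutanoyl chloride F1 (made from 21 as in the first fallback) at C5', the only free ortho carbon, by magnesium-templated ortho-acylation. The product is 4-(benzyloxy)-3-({4-(benzyloxy)-2-hydroxy-6-methoxy-3-[(2R)-2-methylbutanoyl]phenyl}methyl)-6-ethyl-5-methylpyran-2-one F6. Hydrogenolysis of F6 (H2, 10% Pd/C, EtOAc) should then give 24.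

Further compounds
F1 | step 9 | (2R)-2-methylbutanoyl chloride | ClC(=O)[C@H](C)CC
F2 | step 9 | (2R)-2-methyl-1-(2,4,6-trihydroxyphenyl)butan-1-one | O=C([C@H](C)CC)c1c(O)cc(O)cc1O
F3 | step 9 | (2R)-1-(2,6-dihydroxy-4-methoxyphenyl)-2-methylbutan-1-one | O=C([C@H](C)CC)c1c(O)cc(OC)cc1O
F4 | step 9 | (2R)-1-{3-[(dimethylamino)methyl]-2,6-dihydroxy-4-methoxyphenyl}-2-methylbutan-1-one | CN(C)Cc1c(OC)cc(O)c(C(=O)[C@H](C)CC)c1O
F5 | step 7 | tributyl(methoxyethynyl)stannane | CCCC[Sn](CCCC)(CCCC)C#COC
F6 | step 12 | 4-(benzyloxy)-3-({4-(benzyloxy)-2-hydroxy-6-methoxy-3-[(2R)-2-methylbutanoyl]phenyl}methyl)-6-ethyl-5-methylpyran-2-one | CCc1oc(=O)c(Cc2c(OC)cc(OCc3ccccc3)c(C(=O)[C@H](C)CC)c2O)c(OCc2ccccc2)c1C
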